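**Strategy.** Numbering: carbocycle (ring B) C1–C6 with C1 on the oxane (ring A), C3–Br, C4(Me)–Cl; C7 the ring-A quaternary carbon, C8–OAc, C10–Br, C11 gem-dimethyl. C2–C5 plus the C4 methyl are an isoprene unit and C1/C6 a vinyl group on carbonyl C7, so a Lewis-acid Diels–Alder reaction closes ring B by forming C5–C6 and C1–C2 at once, sets C1 and leaves the C3=C4 olefin for the halogens. The precursor is acyclic (R)-4-silyloxy-7-methylocta-1,6-dien-3-one; its stereocentre (C8) relays to C1, C7 (methyl addition) and C10 (bromoetherification). The trans-diequatorial C3-Br/C4-Cl pair comes from a reagent-controlled epoxide through a bromonium relay.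

Key step: step 5

Remark (assumption): compounds 1, 2, 5 and 11 are taken as purchasable. TBS = tert-butyldimethylsilyl. "Syn/anti" in ring B refers to the face relative to the C1–C7 bond.

Step 1
Reactants: 1 (S)-4-benzyloxazolidin-2-one; 2 2-[(tert-butyldimethylsilyl)oxy]acetic acid
Product: 4 (S)-4-benzyl-3-{2-[(tert-butyldimethylsilyl)oxy]acetyl}oxazolidin-2-one, via mixed pivalic anhydride 3 (not isolated)
Conditions: 2, t-BuCOCl, Et3N, THF, −20 °C; then 1, LiCl, −20 °C → rt
Reagents that add atoms: none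
Why: Mixed-anhydride N-acylation of the oxazolidinone (LiCl/Et3N activation); no stereocentre is created.

Step 2
Reactants: 4 (S)-4-benzyl-3-{2-[(tert-butyldimethylsilyl)oxy]acetyl}oxazolidin-2-one; 5 1-bromo-3-methylbut-2-ene (prenyl bromide)
Product: 7 (S)-4-benzyl-3-{(R)-2-[(tert-butyldimethylsilyl)oxy]-5-methylhex-4-enoyl}oxazolidin-2-one, via sodium enolate 6 (not isolated)
Conditions: NaN(SiMe3)2, THF, −78 °C; then 5, −78 → −45 °C
Reagents that add atoms: none
Why: Evans auxiliary alkylation: the chelated sodium Z-enolate should be alkylated by the allylic bromide on the face opposite the benzyl group, setting the future C8 as R.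

Step 3
Reactants: 7 (S)-4-benzyl-3-{(R)-2-[(tert-butyldimethylsilyl)oxy]-5-methylhex-4-enoyl}oxazolidin-2-one
Product: 8 (R)-2-[(tert-butyldimethylsilyl)oxy]-N-methoxy-N,5-dimethylhex-4-enamide
Conditions: MeNH(OMe)·HCl, AlMe3, CH2Cl2, −15 → 0 °C
Reagents that add atoms: N,O-dimethylhydroxylamine hydrochloride, CNOC.Cl
Why: Weinreb amide formation by aluminium amide transamidation at the exocyclic imide carbonyl, which frees the auxiliary and leaves C8 untouched.

Step 4
Reactants: 8 (R)-2-[(tert-butyldimethylsilyl)oxy]-N-methoxy-N,5-dimethylhex-4-enamide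
Product: 10 (R)-4-[(tert-butyldimethylsilyl)oxy]-7-methylocta-1,6-dien-3-one, via magnesium hemiaminal chelate 9 (not isolated)
Conditions: CH2=CHMgBr, THF, −78 → 0 °C; inverse quench into cold 1 M HCl
Reagents that add atoms: vinylmagnesium bromide, C=C[Mg]Br
Why: Weinreb ketone synthesis: the chelated tetrahedral adduct resists a second addition and collapses to the vinyl ketone on acidic quench; no new stereocentre.

Step 5
Reactants: 10 (R)-4-[(tert-butyldimethylsilyl)oxy]-7-methylocta-1,6-dien-3-one; 11 isoprene (2-methylbuta-1,3-diene)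
Product: 12 (R)-2-[(tert-butyldimethylsilyl)oxy]-5-methyl-1-[(S)-4-methylcyclohex-3-en-1-yl]hex-4-en-1-one
Conditions: 11 (8 equiv), BF3·OEt2 (0.5 equiv), CH2Cl2, −78 °C
Reagents that add atoms: none
Why: Lewis-acid-catalysed Diels–Alder reaction: the boron-bound s-cis enone and isoprene combine in a concerted but asynchronous [4+2] cycloaddition in which the C5–C6 bond to the enone β-carbon leads and C1–C2 follows; the closest known reaction type is the BF3- or AlCl3-promoted addition of isoprene to alkyl vinyl ketones. Ring B is closed intermolecularly in a suprafacial six-membered [4+2] mode. The new stereocentre C1 is controlled by C8: the silyl ether cannot chelate boron, so the enone should react through the dipole-minimised rotamer (C8–O anti to C7=O, Cornforth-type) in which the C9 chain covers one face, and isoprene adds to the other to give 1S. The step needs 1,4-("para") regioselectivity, secured by the match of the larger HOMO coefficient at the diene terminus next to the methyl-bearing carbon (C5) with the activated β-carbon (C6), and chemoselectivity over attack of the prenyl olefin on the activated enone, secured by excess diene at −78 °C. The C3=C4 olefin of the adduct sits where bromine and chlorine are required later.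

Step 6
Reactants: 12 (R)-2-[(tert-butyldimethylsilyl)oxy]-5-methyl-1-[(S)-4-methylcyclohex-3-en-1-yl]hex-4-en-1-one
Product: 13 (2R,3R)-3-[(tert-butyldimethylsilyl)oxy]-6-methyl-2-[(S)-4-methylcyclohex-3-en-1-yl]hept-5-en-2-ol
Conditions: MeLi, THF, −78 °C
Reagents that add atoms: methyllithium, [Li]C
Why: 1,2-Addition of an organolithium under non-chelating conditions (Cornforth/polar Felkin–Anh control): with the bulky silyl ether unable to chelate lithium, methyl should attack the ketone face anti to the C9 chain, setting C7 as R (anti adduct).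

Step 7
Reactants: 13 (2R,3R)-3-[(tert-butyldimethylsilyl)oxy]-6-methyl-2-[(S)-4-methylcyclohex-3-en-1-yl]hept-5-en-2-ol
Product: 14 tert-butyl({(2R,3R,5R)-5-bromo-2,6,6-trimethyl-2-[(S)-4-methylcyclohex-3-en-1-yl]oxan-3-yl}oxy)dimethylsilane
Conditions: 2,4,4,6-tetrabromocyclohexa-2,5-dien-1-one, MeNO2, 0 °C → rt, dark
Reagents that add atoms: 2,4,4,6-tetrabromocyclohexa-2,5-dien-1-one, O=C1C(Br)=CC(Br)(Br)C=C1Br
Why: Bromoetherification (6-endo, Markovnikov): the tertiary C7 hydroxyl should capture the side-chain bromonium at C11 through a chair with the cyclohexenyl group and bromine equatorial, setting C10 as R, while bromonium formation at the ring-B olefin, which has no nucleophile in reach, is reversible.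

Step 8
Reactants: 14 tert-butyl({(2R,3R,5R)-5-bromo-2,6,6-trimethyl-2-[(S)-4-methylcyclohex-3-en-1-yl]oxan-3-yl}oxy)dimethylsilane
Product: 15 (2R,3R,5R)-5-bromo-2,6,6-trimethyl-2-[(S)-4-methylcyclohex-3-en-1-yl]oxan-3-ol
Conditions: HF·pyridine, THF, 0 °C → rt
Reagents that add atoms: none
Why: Fluoride-driven desilylation (strong Si–F bond) under non-basic conditions that spare the secondary bromide and the olefin.

Step 9
Reactants: 15 (2R,3R,5R)-5-bromo-2,6,6-trimethyl-2-[(S)-4-methylcyclohex-3-en-1-yl]oxan-3-ol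
Product: 16 (2R,3R,5R)-5-bromo-2,6,6-trimethyl-2-[(S)-4-methylcyclohex-3-en-1-yl]oxan-3-yl acetate
Conditions: Ac2O, 4-(dimethylamino)pyridine, pyridine, rt
Reagents that add atoms: acetic anhydride, CC(=O)OC(C)=O
Why: Nucleophile-catalysed acylation of the hindered axial secondary alcohol, the only free hydroxyl left.

Step 10
Reactants: 16 (2R,3R,5R)-5-bromo-2,6,6-trimethyl-2-[(S)-4-methylcyclohex-3-en-1-yl]oxan-3-yl acetate
Product: 17 (2R,3R,5R)-5-bromo-2,6,6-trimethyl-2-[(1R,3S,6S)-6-methyl-7-oxabicyclo[4.1.0]heptan-3-yl]oxan-3-yl acetate (3R,4S-epoxide, oxygen anti to C7)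
Conditions: 1,2:4,5-di-O-isopropylidene-β-D-erythro-hexo-2,3-diulo-2,6-pyranose (0.3 equiv), KHSO5 (as 2KHSO5·KHSO4·K2SO4), K2CO3, Bu4NHSO4, MeCN/CH2(OMe)2–aq Na2B4O7 buffer (pH 10.5), 0 °C
Reagents that add atoms: potassium peroxymonosulfate KHSO5, [K+].[O-]S(=O)(=O)OO
Why: Shi epoxidation: the chiral dioxirane from the D-fructose-derived ketone should choose the olefin face by reagent control (spiro transition state, the remote C1 has little say), giving the epoxide with oxygen anti to the C1 substituent.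

Step 11
Reactants: 17 (3R,4S)-epoxide
Product: 18 (2R,3R,5R)-5-bromo-2-[(1S,3R,4R)-4-bromo-3-hydroxy-4-methylcyclohexyl]-2,6,6-trimethyloxan-3-yl acetate
Conditions: HBr (33% in AcOH, 1.2 equiv), CH2Cl2, −20 °C
Reagents that add atoms: hydrogen bromide, Br
Why: Acid-mediated epoxide opening in which the trans-diaxial (Fürst–Plattner) and Markovnikov preferences coincide: bromide should enter axially at tertiary C4 with inversion, syn to the C1 substituent, leaving the axial C3 hydroxyl.

Step 12
Reactants: 18 trans-diaxial bromohydrin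
Product: 21 8-acetylcaespitol, via alkoxyphosphonium chloride 19 (not isolated), via 8-acetylisocaespitol 20 (not isolated)
Conditions: Ph3P, N-chlorosuccinimide, CH2Cl2, 0 °C → rt; then toluene, 100 °C
Reagents that add atoms: N-chlorosuccinimide, O=C1CCC(=O)N1Cl
Why: Appel-type activation with neighbouring-group participation: the antiperiplanar tertiary bromide should expel phosphine oxide to give a bromonium ion on the ring-B face syn to the C1 substituent, which chloride opens at C4 (target, 3S,4S) or at C3 (20), and heating should convert 20 into the diequatorial target by suprafacial 1,2-interchange of the two halogens (dyotropic rearrangement).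

**Compound list**

1 | (S)-4-benzyloxazolidin-2-one | O=C1OC[C@H](Cc2ccccc2)N1 | starting material
2 | 2-[(tert-butyldimethylsilyl)oxy]acetic acid | CC(C)(C)[Si](C)(C)OCC(=O)O | starting material
3 | 2-[(tert-butyldimethylsilyl)oxy]acetic pivalic anhydride | CC(C)(C)[Si](C)(C)OCC(=O)OC(=O)C(C)(C)C | intermediate
4 | (S)-4-benzyl-3-{2-[(tert-butyldimethylsilyl)oxy]acetyl}oxazolidin-2-one | CC(C)(C)[Si](C)(C)OCC(=O)N1[C@@H](Cc2ccccc2)COC1=O | intermediate
5 | 1-bromo-3-methylbut-2-ene | CC(C)=CCBr | starting material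
6 | sodium (Z)-enolate of 4 | CC(C)(C)[Si](C)(C)O/C=C(\[O-])N1[C@@H](Cc2ccccc2)COC1=O.[Na+] | intermediate
7 | (S)-4-benzyl-3-{(R)-2-[(tert-butyldimethylsilyl)oxy]-5-methylhex-4-enoyl}oxazolidin-2-one | CC(C)=CC[C@@H](O[Si](C)(C)C(C)(C)C)C(=O)N1[C@@H](Cc2ccccc2)COC1=O | intermediate
8 | (R)-2-[(tert-butyldimethylsilyl)oxy]-N-methoxy-N,5-dimethylhex-4-enamide | CC(C)=CC[C@@H](O[Si](C)(C)C(C)(C)C)C(=O)N(C)OC | intermediate
9 | bromomagnesium alkoxide of the vinyl adduct of 8 (chelated hemiaminal) | C=CC([O-])(N(C)OC)[C@@H](CC=C(C)C)O[Si](C)(C)C(C)(C)C.[Mg+2].[Br-] | intermediate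
10 | (R)-4-[(tert-butyldimethylsilyl)oxy]-7-methylocta-1,6-dien-3-one | C=CC(=O)[C@@H](CC=C(C)C)O[Si](C)(C)C(C)(C)C | intermediate
11 | isoprene (2-methylbuta-1,3-diene) | C=CC(C)=C | starting material
12 | (R)-2-[(tert-butyldimethylsilyl)oxy]-5-methyl-1-[(S)-4-methylcyclohex-3-en-1-yl]hex-4-en-1-one | O=C([C@H]1CCC(C)=CC1)[C@@H](CC=C(C)C)O[Si](C)(C)C(C)(C)C | intermediate
13 | (2R,3R)-3-[(tert-butyldimethylsilyl)oxy]-6-methyl-2-[(S)-4-methylcyclohex-3-en-1-yl]hept-5-en-2-ol | C[C@@](O)([C@H]1CCC(C)=CC1)[C@@H](CC=C(C)C)O[Si](C)(C)C(C)(C)C | intermediate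
14 | tert-butyl({(2R,3R,5R)-5-bromo-2,6,6-trimethyl-2-[(S)-4-methylcyclohex-3-en-1-yl]oxan-3-yl}oxy)dimethylsilane | CC(C)(C)[Si](C)(C)O[C@@H]1C[C@@H](Br)C(C)(C)O[C@]1(C)[C@H]1CCC(C)=CC1 | intermediate
15 | (2R,3R,5R)-5-bromo-2,6,6-trimethyl-2-[(S)-4-methylcyclohex-3-en-1-yl]oxan-3-ol | O[C@@H]1C[C@@H](Br)C(C)(C)O[C@]1(C)[C@H]1CCC(C)=CC1 | intermediate
16 | (2R,3R,5R)-5-bromo-2,6,6-trimethyl-2-[(S)-4-methylcyclohex-3-en-1-yl]oxan-3-yl acetate | CC(=O)O[C@@H]1C[C@@H](Br)C(C)(C)O[C@]1(C)[C@H]1CCC(C)=CC1 | intermediate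
17 | (2R,3R,5R)-5-bromo-2,6,6-trimethyl-2-[(1R,3S,6S)-6-methyl-7-oxabicyclo[4.1.0]heptan-3-yl]oxan-3-yl acetate | CC(=O)O[C@@H]1C[C@@H](Br)C(C)(C)O[C@]1(C)[C@H]1CC[C@]2(C)O[C@@H]2C1 | intermediate
18 | (2R,3R,5R)-5-bromo-2-[(1S,3R,4R)-4-bromo-3-hydroxy-4-methylcyclohexyl]-2,6,6-trimethyloxan-3-yl acetate | CC(=O)O[C@@H]1C[C@@H](Br)C(C)(C)O[C@]1(C)[C@H]1CC[C@@](C)(Br)[C@H](O)C1 | intermediate
19 | triphenylphosphonium ether of 18 at the C3 oxygen, chloride salt | CC(=O)O[C@@H]1C[C@@H](Br)C(C)(C)O[C@]1(C)[C@H]1CC[C@@](C)(Br)[C@H](O[P+](c2ccccc2)(c2ccccc2)c2ccccc2)C1.[Cl-] | intermediate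
20 | 8-acetylisocaespitol, (2R,3R,5R)-5-bromo-2-[(1S,3R,4R)-4-bromo-3-chloro-4-methylcyclohexyl]-2,6,6-trimethyloxan-3-yl acetate | CC(=O)O[C@@H]1C[C@@H](Br)C(C)(C)O[C@]1(C)[C@H]1CC[C@@](C)(Br)[C@H](Cl)C1 | intermediate
21 | 8-acetylcaespitol, (2R,3R,5R)-5-bromo-2-[(1S,3S,4S)-3-bromo-4-chloro-4-methylcyclohexyl]-2,6,6-trimethyloxan-3-yl acetate | CC(=O)O[C@@H]1C[C@@H](Br)C(C)(C)O[C@]1(C)[C@H]1CC[C@](C)(Cl)[C@@H](Br)C1 | target

**Totals.** 12 steps in all; longest linear sequence 12 steps (2 → 21).

**Steps most likely to fail**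

Step 5. The remote C8 centre may discriminate the enone faces only weakly, or in the opposite sense if another rotamer reacts, giving the C1 epimer. The prenyl olefin may also attack the boron-activated enone. The fallback moves stereocontrol to an auxiliary and adds the C8 oxygen afterwards. It sets out from isoprene 11. An Et2AlCl-promoted Diels–Alder reaction with (R)-3-acryloyl-4-benzyloxazolidin-2-one F1 (two-point aluminium chelate, diene anti to benzyl) should give (R)-4-benzyl-3-[(S)-4-methylcyclohex-3-ene-1-carbonyl]oxazolidin-2-one F2. Transamidation (MeNH(OMe)·HCl, AlMe3) gives (S)-N-methoxy-N,4-dimethylcyclohex-3-ene-1-carboxamide F3. Addition of 4-methylpent-3-enylmagnesium bromide gives 5-methyl-1-[(S)-4-methylcyclohex-3-en-1-yl]hex-4-en-1-one F4. Kinetic enolisation toward the CH2 group (KN(SiMe3)2, −78 °C) and hydroxylation with the (camphorsulfonyl)oxaziridine enantiomer that delivers the 2R ketol gives (R)-2-hydroxy-5-methyl-1-[(S)-4-methylcyclohex-3-en-1-yl]hex-4-en-1-one F5. Silylation (t-BuMe2SiOSO2CF3, 2,6-lutidine) comes back to the route at 12.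

Step 7. Bromonium transfer to the ring-B olefin, five-membered (5-exo) closure at C10 and a small preference between the two chair transition states (C10 epimer) may erode the cyclisation. The fallback separates ring closure from bromine delivery and sets out from 13. Mercuricyclisation with Hg(OCOCF3)2 (MeNO2, 0 °C; then aqueous KBr) is reversible and should settle on the six-membered ether, the C10 alkylmercury bromide F6. Shi epoxidation of its only olefin as in step 10 gives the (3R,4S)-epoxide F7. Brominative demercuration with retention (Br2, LiBr, pyridine, 0 °C, dark), now with no olefin left to compete, gives the bromo-oxane epoxide silyl ether F8. Desilylation (Bu4NF, AcOH, THF) gives the epoxy alcohol F9, and acetylation (Ac2O, 4-(dimethylamino)pyridine) comes back to the route at 17.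

Step 12. The bromonium ion may hand its bromine to chloride and revert to olefin, which re-adds in the diastereomeric diaxial series. Chloride may also displace the phosphonium directly with inversion at C3, or the thermal halogen interchange may not lie far enough toward the diequatorial isomer. The fallback reverses the roles of the halogens and sets out from 16. Chlorohydroxylation (N-chlorosuccinimide, aqueous acetone, 0 °C) should give, by trans-diaxial Markovnikov opening of the chloronium ion anti to the C1 substituent, the chlorohydrin (3-Cl axial, tertiary 4-OH axial) F10. Ionising substitution of the tertiary alcohol with HBr in AcOH, bromide entering axially anti to chlorine, comes back to the route at 20, which is heated as in step 12.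

**Further compounds**

F1 | step 5 | (R)-3-acryloyl-4-benzyloxazolidin-2-one | C=CC(=O)N1[C@H](Cc2ccccc2)COC1=O
F2 | step 5 | (R)-4-benzyl-3-[(S)-4-methylcyclohex-3-ene-1-carbonyl]oxazolidin-2-one | O=C([C@H]1CCC(C)=CC1)N1[C@H](Cc2ccccc2)COC1=O
F3 | step 5 | (S)-N-methoxy-N,4-dimethylcyclohex-3-ene-1-carboxamide | CON(C)C(=O)[C@H]1CCC(C)=CC1
F4 | step 5 | 5-methyl-1-[(S)-4-methylcyclohex-3-en-1-yl]hex-4-en-1-one | CC(C)=CCCC(=O)[C@H]1CCC(C)=CC1
F5 | step 5 | (R)-2-hydroxy-5-methyl-1-[(S)-4-methylcyclohex-3-en-1-yl]hex-4-en-1-one | CC(C)=CC[C@@H](O)C(=O)[C@H]1CCC(C)=CC1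
F6 | step 7 | bromo{(3R,5R,6R)-5-[(tert-butyldimethylsilyl)oxy]-2,2,6-trimethyl-6-[(S)-4-methylcyclohex-3-en-1-yl]oxan-3-yl}mercury (C10 alkylmercury bromide) | CC(C)(C)[Si](C)(C)O[C@@H]1C[C@@H]([Hg]Br)C(C)(C)O[C@]1(C)[C@H]1CCC(C)=CC1
F7 | step 7 | (3R,4S)-epoxide of F6, oxygen anti to C7 | CC(C)(C)[Si](C)(C)O[C@@H]1C[C@@H]([Hg]Br)C(C)(C)O[C@]1(C)[C@H]1CC[C@]2(C)O[C@@H]2C1
F8 | step 7 | tert-butyldimethylsilyl ether of the C10 bromide (3R,4S)-epoxide | CC(C)(C)[Si](C)(C)O[C@@H]1C[C@@H](Br)C(C)(C)O[C@]1(C)[C@H]1CC[C@]2(C)O[C@@H]2C1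
F9 | step 7 | (2R,3R,5R)-5-bromo-2,6,6-trimethyl-2-[(1R,3S,6S)-6-methyl-7-oxabicyclo[4.1.0]heptan-3-yl]oxan-3-ol | O[C@@H]1C[C@@H](Br)C(C)(C)O[C@]1(C)[C@H]1CC[C@]2(C)O[C@@H]2C1
F10 | step 12 | (2R,3R,5R)-5-bromo-2-[(1S,3R,4R)-3-chloro-4-hydroxy-4-methylcyclohexyl]-2,6,6-trimethyloxan-3-yl acetate | CC(=O)O[C@@H]1C[C@@H](Br)C(C)(C)O[C@]1(C)[C@H]1CC[C@@](C)(O)[C@H](Cl)C1
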